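## Structural features

The target is a 6,8-dioxabicyclo[3.2.2]nonan-7-one. The core is labelled C1 (quaternary: ether oxygen O2, lactone carbonyl C9, C7 and chain A), C3 (ether CH carrying chain B), C4 (carries the methyl group and the lactone oxygen O8), C5, C6 and C7 (CHOH). A 1,4-dioxan-2-one ring (C1–O2–C3–C4–O8–C9) is spanned across C1 and C4 by the three-carbon bridge C5–C6–C7, so an oxepane and a seven-membered lactone share the same atoms. There are four stereocentres in two adjacent pairs, C1/C7 and C3/C4 (1R,3S,4R,7S in these labels). C1 and C4 are bridgeheads and can only be joined cis; chain B on C3 points towards the three-carbon bridge, and the C7 hydroxyl points towards the lactone bridge. Chain A on C1, (Z)-5-hydroxy-4-methylpent-3-enyl, and chain B on C3, (Z)-5-hydroxy-3-methylpent-3-enyl, are both Z-trisubstituted allylic alcohols with the methyl group on different alkene carbons. Fragile features are the strained α-alkoxy lactone with its β-hydroxyl (hydride, alkoxide, retro-aldol cleavage, and translactonisation by any hydroxyl that reaches C9 through a five- or six-membered ring), the allylic alcohols and their Z-geometry. The real difficulty is the pair of fully substituted, oxygen-bearing bridgeheads, above all the relation of quaternary C1 to C3 across the ether oxygen, which no later ring closure can correct. The key step exploits that C4 is tertiary and carries both a methyl group and the acyloxy oxygen O8, which is the radical formed by adding a hydrogen atom to the exocyclic methylene of an enol lactone, and that C5 lies β to the oxygenated C7, i.e. it is the terminus of a vinyl ketone on C1.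

## Logic of the disconnections

35 ⇐ 34. Two O–Si bonds are cut (C7–O and the chain B allylic oxygen). The hydroxyl groups are freed last because a free C7 hydroxyl β to C9 invites retro-aldol cleavage under base. The skeleton is already complete. The forward step must remove a hindered secondary silyl ether without harming the lactone or the allylic alcohols.

34 ⇐ 33 ⇐ 32. In chain A the C–CH2OH bond and then the trisubstituted C=C bond are cut. The Z-alkene then comes from an aldehyde, and the hydroxymethyl carbon enters at the alcohol oxidation level, so no ester has to be reduced beside the lactone. Chain A shrinks to a three-carbon aldehyde. The forward steps need a Z-selective iodo-olefination and a coupling with retention.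

32 ⇐ 30. No skeletal bond is cut; the aldehyde is masked as a dioxolane. The mask lets the chain A handle pass the whole sequence without a free hydroxyl near C9. The forward step needs an acetal cleavage that spares two silyl ethers.

30 ⇐ 24 + 28. The sp3–sp2 bond between the second CH2 of chain B and the methyl-bearing alkene carbon is cut. The Z-geometry is made separately on a four-carbon piece and the core loses five carbons. The forward step needs zinc insertion into a primary iodide beside a lactone and a stereoretentive palladium coupling.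

28 ⇐ 27 ⇐ 25. An O–Si bond, then the C–I and C–H bonds across the alkyne are cut. The alkoxide-directed hydroalumination fixes the Z-geometry from a commercial alkynol. The forward step needs clean iodinolysis of the alkenyl alanate.

24 ⇐ 23 ⇐ 22 ⇐ 21 ⇐ 20. Only functional groups change (C–I, two O–Si operations, the C7–H bond). C7 is reduced straight after the key step so that the β-keto lactone, open to retro-Claisen cleavage, is not carried further. The forward steps need facial control at C7 (hydride from the side of the ether bridge) and removal of a primary silyl ether beside a hindered secondary one.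

20 ⇐ 19. The C4–C5 bond is cut. This removes the bridge, one ring and the C4 stereocentre, leaving a monocyclic dioxanone with an exocyclic methylene on C4 and a vinyl ketone on C1. The forward step needs a C4 radical generated selectively at the enol ester, and the vinyl ketone must stand cis to chain B on the ring.

19 ⇐ 17 (through 18). No skeletal bond is cut; the C5=C6 double bond is hidden as a β-phenylsulfanyl ketone. The reactive enone then appears only one step before it is used. The forward step needs sulfur oxidation that leaves the enol lactone alone.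

17 ⇐ 15 + 16. The C1–CH2 bond of the chain A handle is cut. Making this the last bond to C1 means the electrophile enters the ring enolate anti to chain B, which is exactly the required relation (acyl group cis, handle trans to chain B). The gain is a stereochemically undefined C1 and a commercial bromide. The forward step needs C-alkylation of a hindered β-keto lactone with good facial selectivity.

15 ⇐ 12 + 14, and 14 ⇐ 13. The C1–C7 bond is cut (and the acyl–imidazole bond). C1 becomes a plain CH2 of a glycolate-derived lactone, so both carbon substituents on C1 are introduced under ring control. The forward step needs an enol-lactone enolate that is acylated before it decomposes.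

12 ⇐ 11. The O8–C4 bond is cut. The enol lactone comes from an alkynyl ether acid by cycloisomerisation, and the ring disappears. The forward step needs 6-exo-dig selectivity and no migration of the exocyclic double bond.

11 ⇐ 8 + 9 (through 10). The O2–C1 bond is cut (and the alkynyl C–Si bond). A Williamson etherification joins the C3 carbinol to a two-carbon acid without touching the stereocentre. The forward step needs O-alkylation of a secondary propargylic alkoxide without propargyl–allenyl isomerisation.

8 ⇐ 7 ⇐ 6 ⇐ 3 + 4 (through 5). The C3–H bond (asymmetric reduction) and then the C3–C4 bond (acetylide addition) are cut. C3 is the only stereocentre made by an external chiral reagent. The forward step needs high enantioselectivity in the ynone reduction.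

3 ⇐ 2 ⇐ 1. Functional-group changes on propane-1,3-diol; the forward steps need monoprotection and a mild oxidation.

## Other disconnections considered

Alternative 1: The cut is C1–C7. In the forward sense the aldehyde A1 (C7 aldehyde, C4 as its triethylsilyl ether, chain B complete, O2 carrying a dimethyl butenedioate unit) would be treated with SmI2 and methanol. The C7 ketyl adds 7-exo-trig to the oxygen-bearing alkene carbon and gives the oxepane diester A2, with C1 quaternary and the C7 hydroxyl in place.
- In favour: the closure belongs to the well-known family of ketyl additions to β-alkoxyacrylates. C3 and C4 come from acyclic chemistry, chain B is carried through because divalent samarium leaves isolated alkenes alone, and C7 arrives as the alcohol. On these three points it is the equal or the better of the chosen plan, which needs saturated handles and a separate ketone reduction.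
- Against: two stereocentres (C1 and C7) are created at once in a seven-membered closure without a ring template, so their relation to C3/C4 rests on chelation arguments. Afterwards two methyl esters on C1 must be told apart. The C7 hydroxyl can close a γ-lactone onto the CH2CO2Me arm more easily than the hindered C4 oxygen closes the bridged lactone. Chain A still has to be grown by three carbons from that arm.
- Comparison: structurally both plans make the oxepane by a radical seven-ring closure, but the chosen plan closes it endo on a preformed six-membered ring and creates one centre that has no choice. Mechanistically the samarium step is stoichiometric and also threatens α-alkoxy carbonyl groups, whereas the iron step is catalytic and neutral. In step count the saved ketone reduction is used up by ester differentiation, lactonisation and homologation of chain A.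

Alternative 2: The cut is O2–C3. In the forward sense the seven-membered hydroxy keto lactone A3 (tertiary C1–OH, ketone at C3, both side chains as allylic acetates, C7 silyl ether) would close to its bridged hemiketal. With Me3SiOTf and Et3SiH it would pass through the oxocarbenium ion O2=C3 to the protected target A4.
- In favour: it is the most convergent plan, with both unsaturated chains complete before the key step and only deprotection after it. In step count after the key step it is clearly better than the chosen plan. Hydride should arrive from the side of the flat lactone bridge, away from the substituted three-carbon bridge, which gives the required C3 configuration, so on this centre it is probably the equal.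
- Against: the oxocarbenium ion is flanked by two inductively withdrawing centres (C4 with its acyloxy oxygen, O2 bound to the carbonyl-bearing C1). The tertiary α-hydroxy lactone is a poor nucleophile for hemiketalisation, Et3SiH can reduce the C3 ketone directly, and the silyl triflate can ionise the allylic acetates. A3 must already hold C1, C4 and C7 on a medium-ring lactone, which only moves the main problem into the precursor. The final acetate removal needs base next to the lactone.
- Comparison: structurally the chosen plan fixes C3 first by catalyst control and builds C1 and C4 on it, while this plan fixes C3 last by substrate control. Mechanistically an ionic closure through a destabilised cation is set against a neutral radical closure. The step economy is better after the key step and very probably worse before it.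

Alternative 3: The cuts are O8–C9 and C6–C7. In the forward sense the malonate A5 (C1 a non-stereogenic alkoxymalonate carbon carrying chain A; C4 a free tertiary alcohol with a 2-(phenylsulfonyl)ethyl arm; chain B complete) would be treated with three equivalents of LiN(i-Pr)2. The C4 alkoxide lactonises reversibly onto either ester. The α-sulfonyl carbanion at C6 acylates the remaining ester only in the diastereomer where that ester lies on its side, giving the bridged keto sulfone A6.
- In favour: C1 is not a stereocentre before the step and its configuration follows by geometric necessity from C4. On this point the alternative is better than the chosen plan, whose C1 rests on a diastereoselective alkylation. Two rings and two bonds form in one operation, and the polar chemistry leaves both finished side chains untouched, so no late olefination or coupling is needed; it is also better in steps after the key step.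
- Against: the tertiary alcohol at C4 with its sulfonylethyl arm must be set against C3 by separate asymmetric chemistry, a relation the chosen plan obtains from bridging. A Dieckmann closure of a seven-membered ring competes with proton transfer and retro-reactions under strong base. The sulfone must then be removed next to an α-alkoxy ketone, where dissolving-metal or SmI2 conditions can also cut the C1–O2 bond.
- Comparison: both plans end at the C7 ketone and share the reduction problem (equal). Structurally this plan sets C4 early and lets it dictate C1; the chosen plan does the reverse. Mechanistically strongly basic two-electron chemistry is set against a neutral one-electron step. The overall step count should be similar, with fewer steps after and more before the key step.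

Key step: step 12

Remark on the chemistry: the three-carbon handle on C1 is carried as the 1,3-dioxolane of its terminal aldehyde (same carbon skeleton as an O-protected 3-hydroxypropyl group), because a free 3-hydroxypropyl group beside C9 could translactonise and the aldehyde is what the chain A olefination needs. Abbreviations: TBS = tert-butyldimethylsilyl (TBSO = its ether), TMS = trimethylsilyl.

## Steps

Step 1
Reactants: 1 propane-1,3-diol
Product: 2 3-(TBSO)propan-1-ol
Conditions: NaH (1.0 equiv), THF, 0 °C to rt; TBSCl (1.0 equiv)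
Reagents that add atoms: tert-butyldimethylsilyl chloride, CC(C)(C)[Si](C)(C)Cl
Why: O-Silylation of the sparingly soluble monosodium alkoxide of a symmetrical diol limits double silylation; no stereocentre is involved.

Step 2
Reactants: 2 3-(TBSO)propan-1-ol
Product: 3 3-(TBSO)propanal
Conditions: TEMPO (10 mol %), PhI(OAc)2, CH2Cl2, rt
Reagents that add atoms: none
Why: The TEMPO/PhI(OAc)2 oxidation stops at the aldehyde and is mild enough for a β-silyloxy aldehyde prone to elimination.

Step 3
Reactants: 3 3-(TBSO)propanal; 4 ethynyltrimethylsilane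
Product: 6 rac-5-(TBSO)-1-(trimethylsilyl)pent-1-yn-3-ol, via lithium (trimethylsilyl)acetylide 5 (not isolated)
Conditions: 4, n-BuLi, THF, −78 °C; then 3, −78 °C; aq. NH4Cl
Reagents that add atoms: none
Why: 1,2-Addition of a lithium acetylide to an aldehyde forms the C3–C4 bond; the racemic carbinol is only a carrier for the ketone of step 4.

Step 4
Reactants: 6 rac-5-(TBSO)-1-(trimethylsilyl)pent-1-yn-3-ol
Product: 7 5-(TBSO)-1-(trimethylsilyl)pent-1-yn-3-one
Conditions: Dess–Martin periodinane, CH2Cl2, rt
Reagents that add atoms: none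
Why: Dess–Martin oxidation of a propargylic alcohol gives the silyl-capped ynone, the substrate class of the asymmetric reduction.

Step 5
Reactants: 7 5-(TBSO)-1-(trimethylsilyl)pent-1-yn-3-one
Product: 8 (3S)-5-(TBSO)-1-(trimethylsilyl)pent-1-yn-3-ol
Conditions: RuCl[(S,S)-TsDPEN](p-cymene) (1 mol %), i-PrOH, rt
Reagents that add atoms: none
Why: Noyori asymmetric transfer hydrogenation of an alkynyl ketone; with the (S,S)-ligand hydride is expected on the face that gives the (S)-carbinol (the alkynyl group takes the place of the aryl group in the usual model), which sets C3.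

Step 6
Reactants: 8 (3S)-5-(TBSO)-1-(trimethylsilyl)pent-1-yn-3-ol; 9 bromoacetic acid
Product: 11 2-{[(3S)-5-(TBSO)pent-1-yn-3-yl]oxy}acetic acid, via silylalkynyl ether acid 10 (not isolated)
Conditions: NaH (2.5 equiv), THF, 0 °C to rt; then MeOH, K2CO3 (cat.), rt; HCl (aq.) to pH 3
Reagents that add atoms: none
Why: Williamson etherification of the sodium alkoxide with sodium bromoacetate forms O2–C1 with retention at C3 (its C–O bond is not broken), and methanolic carbonate then removes the alkynyl silyl group; no ester enolate of the open-chain propargyl ether is ever formed, so a [2,3]-Wittig rearrangement cannot occur.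

Step 7
Reactants: 11 2-{[(3S)-5-(TBSO)pent-1-yn-3-yl]oxy}acetic acid
Product: 12 (5S)-5-[2-(TBSO)ethyl]-6-methylidene-1,4-dioxan-2-one
Conditions: Ph3PAuNTf2 (2 mol %), CH2Cl2, rt
Reagents that add atoms: none
Why: Cycloisomerisation of an alkynoic acid with a cationic monovalent gold catalyst: anti-addition of the carboxyl oxygen to the activated terminal alkyne in the 6-exo-dig mode forms O8–C4 and the exocyclic enol lactone; neutral conditions and a short reaction time guard against migration of the double bond into the ring, which would destroy C3.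

Step 8
Reactants: 13 3-(phenylsulfanyl)propanoic acid
Product: 14 1-(1H-imidazol-1-yl)-3-(phenylsulfanyl)propan-1-one
Conditions: 1,1'-carbonyldiimidazole, THF, rt
Reagents that add atoms: 1,1'-carbonyldiimidazole, O=C(n1ccnc1)n1ccnc1
Why: Standard activation of a carboxylic acid as its acyl imidazole, a selective C-acylating agent for lithium enolates.

Step 9
Reactants: 12 (5S)-5-[2-(TBSO)ethyl]-6-methylidene-1,4-dioxan-2-one; 14 1-(1H-imidazol-1-yl)-3-(phenylsulfanyl)propan-1-one
Product: 15 (5S)-5-[2-(TBSO)ethyl]-6-methylidene-3-[3-(phenylsulfanyl)propanoyl]-1,4-dioxan-2-one (C3 epimers and enol)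
Conditions: LiN(SiMe3)2 (2.2 equiv), THF, −78 °C; then 14, −78 °C; AcOH quench
Reagents that add atoms: none
Why: Crossed Claisen acylation of the lactone lithium enolate forms C1–C7; the second equivalent of base stores the product as its stabilised enolate, and the temperature is held at −78 °C because an enol-lactone enolate can fragment to a ketene on warming; the configuration at C1 is irrelevant because it is enolised again in step 10.

Step 10
Reactants: 15 (5S)-5-[2-(TBSO)ethyl]-6-methylidene-3-[3-(phenylsulfanyl)propanoyl]-1,4-dioxan-2-one; 16 2-(2-bromoethyl)-1,3-dioxolane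
Product: 17 (3R,5S)-5-[2-(TBSO)ethyl]-3-[2-(1,3-dioxolan-2-yl)ethyl]-6-methylidene-3-[3-(phenylsulfanyl)propanoyl]-1,4-dioxan-2-one
Conditions: Cs2CO3, NaI (cat.), DMF, 40 °C
Reagents that add atoms: none
Why: C-Alkylation of a cyclic β-keto lactone enolate with a primary halide (iodide formed in situ); chain B at C3 should sit pseudo-axial (allylic strain with the exocyclic methylene when equatorial, no syn-axial hydrogens when axial) and shield one face of the flat enolate, so the electrophile enters anti to it and the quaternary C1 forms with the acyl group cis and the new chain trans to chain B, as the bridging step requires.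

Step 11
Reactants: 17 (3R,5S)-5-[2-(TBSO)ethyl]-3-[2-(1,3-dioxolan-2-yl)ethyl]-6-methylidene-3-[3-(phenylsulfanyl)propanoyl]-1,4-dioxan-2-one
Product: 19 (3R,5S)-5-[2-(TBSO)ethyl]-3-[2-(1,3-dioxolan-2-yl)ethyl]-6-methylidene-3-(prop-2-enoyl)-1,4-dioxan-2-one, via sulfoxide 18 (not isolated)
Conditions: mCPBA (1.0 equiv), CH2Cl2, −78 °C; then toluene, BHT (cat.), 80 °C
Reagents that add atoms: none
Why: A sulfide reacts with a peracid far faster than an enol ester or an acetal, and thermal syn-elimination of the β-keto sulfoxide then unmasks the vinyl ketone only one step before it is used.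

Step 12
Reactants: 19 (3R,5S)-5-[2-(TBSO)ethyl]-3-[2-(1,3-dioxolan-2-yl)ethyl]-6-methylidene-3-(prop-2-enoyl)-1,4-dioxan-2-one
Product: 20 (1R,5R,9S)-9-[2-(TBSO)ethyl]-1-[2-(1,3-dioxolan-2-yl)ethyl]-5-methyl-6,8-dioxabicyclo[3.2.2]nonane-2,7-dione
Conditions: Fe(acac)3 (0.3 equiv), Ph(i-PrO)SiH2 (2.5 equiv), THF/i-PrOH (10:1), 0.01 M, rt to 40 °C
Reagents that add atoms: none
Why: An iron hydride formed from Fe(acac)3 and the silane transfers a hydrogen atom to the exocyclic CH2 of the enol lactone (Markovnikov) and gives the tertiary C4 radical stabilised by O8; this nucleophilic radical adds to the terminal carbon C5 of the vinyl ketone on C1 (intramolecular Giese reaction), and the α-keto radical at C6 is reduced by divalent iron to the enolate and protonated by propan-2-ol, which returns trivalent iron. The closest known reaction type is the Fe(acac)3/silane reductive coupling of heteroatom-substituted donor alkenes with enones. One ring is closed, the seven-membered ring through C4–C5–C6–C7–C1, in the 7-endo-trig mode across the 1,4-positions of the dioxanone held as a boat. The only new stereocentre is C4; it is planar before the step and the three-atom bridge can span only one face, so C1 dictates its configuration. The step needs chemoselectivity between the two alkenes, which their polarity secures: the metal hydride prefers the electron-rich 1,1-disubstituted enol ester, whose radical is tertiary and oxygen-stabilised, over the acceptor alkene. Attack at C5 and not C6 follows from the nucleophilic character of the radical, since 6-exo attack at the α-carbon would be contra-electronic. High dilution and a largely aprotic medium are chosen against bimolecular reduction of the radical and alcoholysis of the activated enol lactone, and the saturated handles leave no other alkene that could accept a hydrogen atom.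

Step 13
Reactants: 20 (1R,5R,9S)-9-[2-(TBSO)ethyl]-1-[2-(1,3-dioxolan-2-yl)ethyl]-5-methyl-6,8-dioxabicyclo[3.2.2]nonane-2,7-dione
Product: 21 (1R,2S,5R,9S)-9-[2-(TBSO)ethyl]-1-[2-(1,3-dioxolan-2-yl)ethyl]-2-hydroxy-5-methyl-6,8-dioxabicyclo[3.2.2]nonan-7-one
Conditions: (R)-2-methyl-CBS-oxazaborolidine (0.3 equiv), catecholborane, toluene, −78 to −40 °C
Reagents that add atoms: none
Why: Corey–Bakshi–Shibata reduction: the ketone is flanked by the quaternary C1 (large) and the C6 methylene (small), so the (R)-catalyst should deliver hydride to the face that gives the (S)-alcohol at C7, with the hydroxyl towards the lactone bridge; catecholborane spares the lactone at this temperature, and early reduction removes the β-keto lactone, which is open to retro-Claisen cleavage.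

Step 14
Reactants: 21 (1R,2S,5R,9S)-9-[2-(TBSO)ethyl]-1-[2-(1,3-dioxolan-2-yl)ethyl]-2-hydroxy-5-methyl-6,8-dioxabicyclo[3.2.2]nonan-7-one
Product: 22 (1R,2S,5R,9S)-2-(TBSO)-9-[2-(TBSO)ethyl]-1-[2-(1,3-dioxolan-2-yl)ethyl]-5-methyl-6,8-dioxabicyclo[3.2.2]nonan-7-one
Conditions: TBSCl, imidazole, DMAP (cat.), DMF, 40 °C
Reagents that add atoms: tert-butyldimethylsilyl chloride, CC(C)(C)[Si](C)(C)Cl
Why: Silylation of a hindered secondary alcohol with the silyl chloride under nucleophilic catalysis; a silyl triflate is avoided because it can open the dioxolane, and the protected hydroxyl can no longer start a retro-aldol cleavage in the basic steps that follow.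

Step 15
Reactants: 22 (1R,2S,5R,9S)-2-(TBSO)-9-[2-(TBSO)ethyl]-1-[2-(1,3-dioxolan-2-yl)ethyl]-5-methyl-6,8-dioxabicyclo[3.2.2]nonan-7-one
Product: 23 (1R,2S,5R,9S)-2-(TBSO)-1-[2-(1,3-dioxolan-2-yl)ethyl]-9-(2-hydroxyethyl)-5-methyl-6,8-dioxabicyclo[3.2.2]nonan-7-one
Conditions: HF·pyridine, pyridine, THF, 0 °C
Reagents that add atoms: none
Why: Buffered HF·pyridine removes a primary silyl ether much faster than a secondary one flanked by a quaternary carbon, and leaves acetal and lactone intact; the freed hydroxyl could reach C9 only through a seven-membered ring.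

Step 16
Reactants: 23 (1R,2S,5R,9S)-2-(TBSO)-1-[2-(1,3-dioxolan-2-yl)ethyl]-9-(2-hydroxyethyl)-5-methyl-6,8-dioxabicyclo[3.2.2]nonan-7-one
Product: 24 (1R,2S,5R,9S)-2-(TBSO)-1-[2-(1,3-dioxolan-2-yl)ethyl]-9-(2-iodoethyl)-5-methyl-6,8-dioxabicyclo[3.2.2]nonan-7-one
Conditions: I2, PPh3, imidazole, CH2Cl2, 0 °C to rt
Reagents that add atoms: iodine, II
Why: Appel-type iodination of a primary alcohol under imidazole buffering, which the acetal and the silyl ether tolerate.

Step 17
Reactants: 25 but-2-yn-1-ol
Product: 27 (2Z)-3-iodobut-2-en-1-ol, via cyclic vinylalanate 26 (not isolated)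
Conditions: NaAlH2(OCH2CH2OCH3)2, THF, 0 °C to rt; then I2, −78 °C to rt
Reagents that add atoms: iodine, II
Why: Alkoxide-directed trans-hydroalumination of a propargylic alcohol places aluminium on C3 cis to the carbinol carbon in a five-membered alanate, and iodinolysis with retention gives the (Z)-iodoalkene.

Step 18
Reactants: 27 (2Z)-3-iodobut-2-en-1-ol
Product: 28 tert-butyl{[(2Z)-3-iodobut-2-en-1-yl]oxy}dimethylsilane
Conditions: TBSCl, imidazole, CH2Cl2, rt
Reagents that add atoms: tert-butyldimethylsilyl chloride, CC(C)(C)[Si](C)(C)Cl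
Why: Routine silylation of a primary allylic alcohol, so that no acidic proton meets the organozinc reagent of step 19.

Step 19
Reactants: 24 (1R,2S,5R,9S)-2-(TBSO)-1-[2-(1,3-dioxolan-2-yl)ethyl]-9-(2-iodoethyl)-5-methyl-6,8-dioxabicyclo[3.2.2]nonan-7-one; 28 tert-butyl{[(2Z)-3-iodobut-2-en-1-yl]oxy}dimethylsilane
Product: 30 (1R,2S,5R,9S)-2-(TBSO)-9-[(3Z)-5-(TBSO)-3-methylpent-3-en-1-yl]-1-[2-(1,3-dioxolan-2-yl)ethyl]-5-methyl-6,8-dioxabicyclo[3.2.2]nonan-7-one, via alkylzinc iodide 29 (not isolated)
Conditions: Zn dust (activated with Me3SiCl and BrCH2CH2Br), DMA, 40 °C; then 28, Pd(PPh3)4 (5 mol %), rt to 40 °C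
Reagents that add atoms: none
Why: Direct zinc insertion into a primary alkyl iodide tolerates lactone, acetal and silyl ethers, and the Negishi coupling of the alkylzinc iodide with the alkenyl iodide proceeds with retention of the Z-geometry, which completes chain B.

Step 20
Reactants: 30 (1R,2S,5R,9S)-2-(TBSO)-9-[(3Z)-5-(TBSO)-3-methylpent-3-en-1-yl]-1-[2-(1,3-dioxolan-2-yl)ethyl]-5-methyl-6,8-dioxabicyclo[3.2.2]nonan-7-one
Product: 32 3-[(1R,2S,5R,9S)-2-(TBSO)-9-[(3Z)-5-(TBSO)-3-methylpent-3-en-1-yl]-5-methyl-7-oxo-6,8-dioxabicyclo[3.2.2]nonan-1-yl]propanal, via collidinium triflate 31 (not isolated)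
Conditions: Et3SiOTf, 2,4,6-collidine, CH2Cl2, 0 °C; then H2O
Reagents that add atoms: water, O
Why: Silyl triflate/collidine cleavage of an aldehyde acetal through a pyridinium N,O-acetal that water hydrolyses; the conditions are non-acidic, so the silyl ethers, the Z-allylic ether and the lactone should survive, and the aldehyde is released without a free hydroxyl that could reach C9.

Step 21
Reactants: 32 3-[(1R,2S,5R,9S)-2-(TBSO)-9-[(3Z)-5-(TBSO)-3-methylpent-3-en-1-yl]-5-methyl-7-oxo-6,8-dioxabicyclo[3.2.2]nonan-1-yl]propanal
Product: 33 (1R,2S,5R,9S)-2-(TBSO)-9-[(3Z)-5-(TBSO)-3-methylpent-3-en-1-yl]-1-[(3Z)-4-iodopent-3-en-1-yl]-5-methyl-6,8-dioxabicyclo[3.2.2]nonan-7-one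
Conditions: EtPPh3I, n-BuLi, THF, rt; I2, −78 °C; NaN(SiMe3)2, −20 °C; then 32, −78 °C
Reagents that add atoms: ethyltriphenylphosphonium iodide, CC[P+](c1ccccc1)(c1ccccc1)c1ccccc1.[I-]; iodine, II
Why: Stork–Zhao-type Wittig olefination with the α-iodoethylidene ylide; kinetic oxaphosphetane formation places iodine cis to the chain and gives the (Z)-2-iodoalkene, and the amide base is kept slightly short of the phosphonium salt so that no free base meets the lactone.

Step 22
Reactants: 33 (1R,2S,5R,9S)-2-(TBSO)-9-[(3Z)-5-(TBSO)-3-methylpent-3-en-1-yl]-1-[(3Z)-4-iodopent-3-en-1-yl]-5-methyl-6,8-dioxabicyclo[3.2.2]nonan-7-one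
Product: 34 (1R,2S,5R,9S)-2-(TBSO)-9-[(3Z)-5-(TBSO)-3-methylpent-3-en-1-yl]-1-[(3Z)-5-hydroxy-4-methylpent-3-en-1-yl]-5-methyl-6,8-dioxabicyclo[3.2.2]nonan-7-one
Conditions: Bu3SnCH2OH, Pd(PPh3)4 (10 mol %), toluene, 80 °C
Reagents that add atoms: (tributylstannyl)methanol, CCCC[Sn](CCCC)(CCCC)CO
Why: Stille coupling of an alkenyl iodide with the hydroxymethyl stannane (the α-oxygenated group transfers in preference to butyl) occurs with retention, so the hydroxymethyl group ends cis to the chain and chain A is complete without any ester reduction beside the lactone.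

Step 23
Reactants: 34 (1R,2S,5R,9S)-2-(TBSO)-9-[(3Z)-5-(TBSO)-3-methylpent-3-en-1-yl]-1-[(3Z)-5-hydroxy-4-methylpent-3-en-1-yl]-5-methyl-6,8-dioxabicyclo[3.2.2]nonan-7-one
Product: 35 (1R,2S,5R,9S)-2-hydroxy-1-[(3Z)-5-hydroxy-4-methylpent-3-en-1-yl]-9-[(3Z)-5-hydroxy-3-methylpent-3-en-1-yl]-5-methyl-6,8-dioxabicyclo[3.2.2]nonan-7-one (CNP0105745.1)
Conditions: HF·pyridine, THF, 0 °C to rt
Reagents that add atoms: none
Why: Fluoride cleavage of both silyl ethers under mildly acidic conditions that the lactone and the allylic alcohols tolerate; no stereocentre is touched.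

## Compound list

1 | propane-1,3-diol | OCCCO | starting material
2 | 3-(TBSO)propan-1-ol | CC(C)(C)[Si](C)(C)OCCCO | intermediate
3 | 3-(TBSO)propanal | CC(C)(C)[Si](C)(C)OCCC=O | intermediate
4 | ethynyltrimethylsilane | C#C[Si](C)(C)C | starting material
5 | lithium (trimethylsilyl)acetylide | [Li]C#C[Si](C)(C)C | intermediate (not isolated)
6 | rac-5-(TBSO)-1-(trimethylsilyl)pent-1-yn-3-ol | CC(C)(C)[Si](C)(C)OCCC(O)C#C[Si](C)(C)C | intermediate
7 | 5-(TBSO)-1-(trimethylsilyl)pent-1-yn-3-one | CC(C)(C)[Si](C)(C)OCCC(=O)C#C[Si](C)(C)C | intermediate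
8 | (3S)-5-(TBSO)-1-(trimethylsilyl)pent-1-yn-3-ol | O[C@@H](CCO[Si](C)(C)C(C)(C)C)C#C[Si](C)(C)C | intermediate
9 | bromoacetic acid | OC(=O)CBr | starting material
10 | 2-{[(3S)-5-(TBSO)-1-(trimethylsilyl)pent-1-yn-3-yl]oxy}acetic acid | OC(=O)CO[C@@H](CCO[Si](C)(C)C(C)(C)C)C#C[Si](C)(C)C | intermediate (not isolated)
11 | 2-{[(3S)-5-(TBSO)pent-1-yn-3-yl]oxy}acetic acid | OC(=O)CO[C@@H](CCO[Si](C)(C)C(C)(C)C)C#C | intermediate
12 | (5S)-5-[2-(TBSO)ethyl]-6-methylidene-1,4-dioxan-2-one | O=C1CO[C@@H](CCO[Si](C)(C)C(C)(C)C)C(=C)O1 | intermediate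
13 | 3-(phenylsulfanyl)propanoic acid | OC(=O)CCSc1ccccc1 | starting material
14 | 1-(1H-imidazol-1-yl)-3-(phenylsulfanyl)propan-1-one | O=C(CCSc1ccccc1)n1ccnc1 | intermediate
15 | (5S)-5-[2-(TBSO)ethyl]-6-methylidene-3-[3-(phenylsulfanyl)propanoyl]-1,4-dioxan-2-one (C3 epimers and enol) | O=C1C(C(=O)CCSc2ccccc2)O[C@@H](CCO[Si](C)(C)C(C)(C)C)C(=C)O1 | intermediate
16 | 2-(2-bromoethyl)-1,3-dioxolane | BrCCC1OCCO1 | starting material
17 | (3R,5S)-5-[2-(TBSO)ethyl]-3-[2-(1,3-dioxolan-2-yl)ethyl]-6-methylidene-3-[3-(phenylsulfanyl)propanoyl]-1,4-dioxan-2-one | O1CCOC1CC[C@]2(C(=O)CCSc3ccccc3)O[C@@H](CCO[Si](C)(C)C(C)(C)C)C(=C)OC2=O | intermediate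
18 | (3R,5S)-5-[2-(TBSO)ethyl]-3-[2-(1,3-dioxolan-2-yl)ethyl]-6-methylidene-3-[3-(phenylsulfinyl)propanoyl]-1,4-dioxan-2-one (sulfur epimers) | O1CCOC1CC[C@]2(C(=O)CCS(=O)c3ccccc3)O[C@@H](CCO[Si](C)(C)C(C)(C)C)C(=C)OC2=O | intermediate (not isolated)
19 | (3R,5S)-5-[2-(TBSO)ethyl]-3-[2-(1,3-dioxolan-2-yl)ethyl]-6-methylidene-3-(prop-2-enoyl)-1,4-dioxan-2-one | O1CCOC1CC[C@]2(C(=O)C=C)O[C@@H](CCO[Si](C)(C)C(C)(C)C)C(=C)OC2=O | intermediate
20 | (1R,5R,9S)-9-[2-(TBSO)ethyl]-1-[2-(1,3-dioxolan-2-yl)ethyl]-5-methyl-6,8-dioxabicyclo[3.2.2]nonane-2,7-dione | O1CCOC1CC[C@@]23O[C@@H](CCO[Si](C)(C)C(C)(C)C)[C@@](C)(CCC2=O)OC3=O | intermediate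
21 | (1R,2S,5R,9S)-9-[2-(TBSO)ethyl]-1-[2-(1,3-dioxolan-2-yl)ethyl]-2-hydroxy-5-methyl-6,8-dioxabicyclo[3.2.2]nonan-7-one | O1CCOC1CC[C@@]23O[C@@H](CCO[Si](C)(C)C(C)(C)C)[C@@](C)(CC[C@@H]2O)OC3=O | intermediate
22 | (1R,2S,5R,9S)-2-(TBSO)-9-[2-(TBSO)ethyl]-1-[2-(1,3-dioxolan-2-yl)ethyl]-5-methyl-6,8-dioxabicyclo[3.2.2]nonan-7-one | O1CCOC1CC[C@@]23O[C@@H](CCO[Si](C)(C)C(C)(C)C)[C@@](C)(CC[C@@H]2O[Si](C)(C)C(C)(C)C)OC3=O | intermediate
23 | (1R,2S,5R,9S)-2-(TBSO)-1-[2-(1,3-dioxolan-2-yl)ethyl]-9-(2-hydroxyethyl)-5-methyl-6,8-dioxabicyclo[3.2.2]nonan-7-one | O1CCOC1CC[C@@]23O[C@@H](CCO)[C@@](C)(CC[C@@H]2O[Si](C)(C)C(C)(C)C)OC3=O | intermediate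
24 | (1R,2S,5R,9S)-2-(TBSO)-1-[2-(1,3-dioxolan-2-yl)ethyl]-9-(2-iodoethyl)-5-methyl-6,8-dioxabicyclo[3.2.2]nonan-7-one | O1CCOC1CC[C@@]23O[C@@H](CCI)[C@@](C)(CC[C@@H]2O[Si](C)(C)C(C)(C)C)OC3=O | intermediate
25 | but-2-yn-1-ol | CC#CCO | starting material
26 | sodium 2,2-bis(2-methoxyethoxy)-3-methyl-2,5-dihydro-1,2-oxaaluminol-2-uide (cyclic vinylalanate) | [Na+].COCCO[Al-]1(OCCOC)OCC=C1C | intermediate (not isolated)
27 | (2Z)-3-iodobut-2-en-1-ol | C/C(I)=C/CO | intermediate
28 | tert-butyl{[(2Z)-3-iodobut-2-en-1-yl]oxy}dimethylsilane | C/C(I)=C/CO[Si](C)(C)C(C)(C)C | intermediate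
29 | {2-[(1R,2S,5R,9S)-2-(TBSO)-1-[2-(1,3-dioxolan-2-yl)ethyl]-5-methyl-7-oxo-6,8-dioxabicyclo[3.2.2]nonan-9-yl]ethyl}zinc iodide | O1CCOC1CC[C@@]23O[C@@H](CC[Zn]I)[C@@](C)(CC[C@@H]2O[Si](C)(C)C(C)(C)C)OC3=O | intermediate (not isolated)
30 | (1R,2S,5R,9S)-2-(TBSO)-9-[(3Z)-5-(TBSO)-3-methylpent-3-en-1-yl]-1-[2-(1,3-dioxolan-2-yl)ethyl]-5-methyl-6,8-dioxabicyclo[3.2.2]nonan-7-one | O1CCOC1CC[C@@]23O[C@@H](CC/C(C)=C\CO[Si](C)(C)C(C)(C)C)[C@@](C)(CC[C@@H]2O[Si](C)(C)C(C)(C)C)OC3=O | intermediate
31 | 2,4,6-trimethyl-1-{1-[2-(triethylsilyloxy)ethoxy]-3-[(1R,2S,5R,9S)-2-(TBSO)-9-[(3Z)-5-(TBSO)-3-methylpent-3-en-1-yl]-5-methyl-7-oxo-6,8-dioxabicyclo[3.2.2]nonan-1-yl]propyl}pyridinium triflate (N,O-acetal epimers) | Cc1cc(C)[n+](C(CC[C@@]23O[C@@H](CC/C(C)=C\CO[Si](C)(C)C(C)(C)C)[C@@](C)(CC[C@@H]2O[Si](C)(C)C(C)(C)C)OC3=O)OCCO[Si](CC)(CC)CC)c(C)c1.[O-]S(=O)(=O)C(F)(F)F | intermediate (not isolated)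
32 | 3-[(1R,2S,5R,9S)-2-(TBSO)-9-[(3Z)-5-(TBSO)-3-methylpent-3-en-1-yl]-5-methyl-7-oxo-6,8-dioxabicyclo[3.2.2]nonan-1-yl]propanal | O=CCC[C@@]12O[C@@H](CC/C(C)=C\CO[Si](C)(C)C(C)(C)C)[C@@](C)(CC[C@@H]1O[Si](C)(C)C(C)(C)C)OC2=O | intermediate
33 | (1R,2S,5R,9S)-2-(TBSO)-9-[(3Z)-5-(TBSO)-3-methylpent-3-en-1-yl]-1-[(3Z)-4-iodopent-3-en-1-yl]-5-methyl-6,8-dioxabicyclo[3.2.2]nonan-7-one | C/C(I)=C/CC[C@@]12O[C@@H](CC/C(C)=C\CO[Si](C)(C)C(C)(C)C)[C@@](C)(CC[C@@H]1O[Si](C)(C)C(C)(C)C)OC2=O | intermediate
34 | (1R,2S,5R,9S)-2-(TBSO)-9-[(3Z)-5-(TBSO)-3-methylpent-3-en-1-yl]-1-[(3Z)-5-hydroxy-4-methylpent-3-en-1-yl]-5-methyl-6,8-dioxabicyclo[3.2.2]nonan-7-one | C/C(=C/CC[C@@]12O[C@@H](CC/C(C)=C\CO[Si](C)(C)C(C)(C)C)[C@@](C)(CC[C@@H]1O[Si](C)(C)C(C)(C)C)OC2=O)CO | intermediate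
35 | (1R,2S,5R,9S)-2-hydroxy-1-[(3Z)-5-hydroxy-4-methylpent-3-en-1-yl]-9-[(3Z)-5-hydroxy-3-methylpent-3-en-1-yl]-5-methyl-6,8-dioxabicyclo[3.2.2]nonan-7-one | C/C(=C/CC[C@@]12O[C@@H](CC/C(C)=C\CO)[C@@](C)(CC[C@@H]1O)OC2=O)CO | target

## Step count and least certain steps

Total: 23 steps. Longest linear sequence: 20 steps (steps 1–7, 9–16 and 19–23).

Step 12 (key step). Most likely to go wrong: the C4 radical is reduced by a second hydrogen-atom transfer before the slow 7-endo closure, or hydrogen-atom transfer goes to the enone, or the doubly activated enol lactone is opened by the alcohol. Fallback (the same radical made from a carbon–sulfur bond under tin hydride, where the hydrogen donor can be kept scarce):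
- The fallback sets out from 11. Markovnikov hydrothiolation of the terminal alkyne (PhSH, Pd(OAc)2 cat., THF) should give the vinyl sulfide acid F1.
- Acid-catalysed closure through the thionium ion (TsOH cat., CH2Cl2) should give the O,S-ketal lactone F2.
- The operations of steps 9, 10 and 11 then lead to the acyl lactone F3, the alkylated lactone F4 and the vinyl ketone F5. In the oxidation the unhindered alkyl aryl sulfide is expected to react before the hindered ketal sulfur.
- Bu3SnH (slow addition), AIBN, benzene, 80 °C cleaves the C4–S bond, and the tertiary radical closes onto the enone, which returns to the route at 20.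

Step 10. Most likely to go wrong: O-alkylation of the ambident enolate, a slow reaction of the unactivated halide that lets loss of thiophenol or decay of the enol lactone compete, or insufficient facial selectivity. Fallback: from 15, conjugate addition to acrolein (Et3N cat., CH2Cl2, 0 °C), again anti to chain B, gives the aldehyde F6. Aldehyde-selective Noyori acetalisation (Me3SiOCH2CH2OSiMe3, Me3SiOTf cat., CH2Cl2, −78 °C) returns to the route at 17.

Step 9. Most likely to go wrong: fragmentation of the enol-lactone enolate to a ketene, or O-acylation and double acylation. Fallback: from 12, aldol addition with only one equivalent of base (LiN(SiMe3)2, THF, −78 °C, then 3-(phenylsulfanyl)propanal), in which the enolate is consumed at once, gives the β-hydroxy lactone F7. Dess–Martin oxidation returns to the route at 15.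

Step 13. Most likely to go wrong: poor facial selectivity, because the bridged ketone may impose its own preference against the catalyst. Fallback: from 20, if hydride arrives on the wrong face the C7-epimeric alcohol F8 results. Mitsunobu inversion with chloroacetic acid (PPh3, DIAD, toluene) gives the inverted chloroacetate F9, which thiourea and NaHCO3 cleave without touching the lactone, returning to the route at 21. The weak point is the hindered, neopentyl-like carbinol.

Step 21. Most likely to go wrong: low conversion, erosion of the Z-selectivity, or enolisation of the aldehyde by the basic ylide. Fallback: from 32, Still–Gennari olefination (ethyl 2-[bis(2,2,2-trifluoroethoxy)phosphoryl]propanoate, KN(SiMe3)2, 18-crown-6, THF, −78 °C) gives the (Z)-enoate F10. Reduction with i-Bu2AlH at −78 °C returns to the route at 34, skipping 33. The risk is then moved to the chemoselectivity between the conjugated ester and the hindered lactone.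

## Further compounds

F1 | step 12 | 2-{[(3S)-5-(TBSO)-2-(phenylsulfanyl)pent-1-en-3-yl]oxy}acetic acid | OC(=O)CO[C@@H](CCO[Si](C)(C)C(C)(C)C)C(=C)Sc1ccccc1
F2 | step 12 | (5S)-5-[2-(TBSO)ethyl]-6-methyl-6-(phenylsulfanyl)-1,4-dioxan-2-one (C6 epimers) | O=C1CO[C@@H](CCO[Si](C)(C)C(C)(C)C)C(C)(Sc2ccccc2)O1
F3 | step 12 | (5S)-5-[2-(TBSO)ethyl]-6-methyl-6-(phenylsulfanyl)-3-[3-(phenylsulfanyl)propanoyl]-1,4-dioxan-2-one | O=C1C(C(=O)CCSc2ccccc2)O[C@@H](CCO[Si](C)(C)C(C)(C)C)C(C)(Sc2ccccc2)O1
F4 | step 12 | (3R,5S)-5-[2-(TBSO)ethyl]-3-[2-(1,3-dioxolan-2-yl)ethyl]-6-methyl-6-(phenylsulfanyl)-3-[3-(phenylsulfanyl)propanoyl]-1,4-dioxan-2-one | O1CCOC1CC[C@]2(C(=O)CCSc3ccccc3)O[C@@H](CCO[Si](C)(C)C(C)(C)C)C(C)(Sc3ccccc3)OC2=O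
F5 | step 12 | (3R,5S)-5-[2-(TBSO)ethyl]-3-[2-(1,3-dioxolan-2-yl)ethyl]-6-methyl-6-(phenylsulfanyl)-3-(prop-2-enoyl)-1,4-dioxan-2-one | O1CCOC1CC[C@]2(C(=O)C=C)O[C@@H](CCO[Si](C)(C)C(C)(C)C)C(C)(Sc3ccccc3)OC2=O
F6 | step 10 | 3-[(3R,5S)-5-[2-(TBSO)ethyl]-6-methylidene-2-oxo-3-[3-(phenylsulfanyl)propanoyl]-1,4-dioxan-3-yl]propanal | O=CCC[C@]1(C(=O)CCSc2ccccc2)O[C@@H](CCO[Si](C)(C)C(C)(C)C)C(=C)OC1=O
F7 | step 9 | (5S)-5-[2-(TBSO)ethyl]-3-[1-hydroxy-3-(phenylsulfanyl)propyl]-6-methylidene-1,4-dioxan-2-one (diastereomers) | O=C1C(C(O)CCSc2ccccc2)O[C@@H](CCO[Si](C)(C)C(C)(C)C)C(=C)O1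
F8 | step 13 | (1R,2R,5R,9S)-9-[2-(TBSO)ethyl]-1-[2-(1,3-dioxolan-2-yl)ethyl]-2-hydroxy-5-methyl-6,8-dioxabicyclo[3.2.2]nonan-7-one | O1CCOC1CC[C@@]23O[C@@H](CCO[Si](C)(C)C(C)(C)C)[C@@](C)(CC[C@H]2O)OC3=O
F9 | step 13 | (1R,2S,5R,9S)-9-[2-(TBSO)ethyl]-1-[2-(1,3-dioxolan-2-yl)ethyl]-5-methyl-7-oxo-6,8-dioxabicyclo[3.2.2]nonan-2-yl chloroacetate | O1CCOC1CC[C@@]23O[C@@H](CCO[Si](C)(C)C(C)(C)C)[C@@](C)(CC[C@@H]2OC(=O)CCl)OC3=O
F10 | step 21 | ethyl (2Z)-5-[(1R,2S,5R,9S)-2-(TBSO)-9-[(3Z)-5-(TBSO)-3-methylpent-3-en-1-yl]-5-methyl-7-oxo-6,8-dioxabicyclo[3.2.2]nonan-1-yl]-2-methylpent-2-enoate | CCOC(=O)/C(C)=C\CC[C@@]12O[C@@H](CC/C(C)=C\CO[Si](C)(C)C(C)(C)C)[C@@](C)(CC[C@@H]1O[Si](C)(C)C(C)(C)C)OC2=O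
A1 | alternative 1 | dimethyl 2-{[(3Z,6S,7R)-1-(TBSO)-3,7-dimethyl-10-oxo-7-(triethylsilyloxy)dec-2-en-6-yl]oxy}but-2-enedioate (alkene geometry of the butenedioate left open) | O=CCC[C@@](C)(O[Si](CC)(CC)CC)[C@H](CC/C(C)=C\CO[Si](C)(C)C(C)(C)C)OC(=CC(=O)OC)C(=O)OC
A2 | alternative 1 | oxepane diester with C1 quaternary and C7 hydroxyl (product of the ketyl addition) | COC(=O)C[C@@]1(C(=O)OC)O[C@@H](CC/C(C)=C\CO[Si](C)(C)C(C)(C)C)[C@@](C)(CC[C@@H]1O)O[Si](CC)(CC)CC
A3 | alternative 2 | seven-membered hydroxy keto lactone (C1 hydroxyl, C3 ketone, two allylic acetates, C7 triethylsilyl ether) | CC(=O)OC/C(C)=C\CC[C@@]1(O)[C@@H](O[Si](CC)(CC)CC)CC[C@](C)(C(=O)CC/C(C)=C\COC(C)=O)OC1=O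
A4 | alternative 2 | protected target (two allylic acetates, C7 triethylsilyl ether) | CC(=O)OC/C(C)=C\CC[C@@]12O[C@@H](CC/C(C)=C\COC(C)=O)[C@@](C)(CC[C@@H]1O[Si](CC)(CC)CC)OC2=O
A5 | alternative 3 | dimethyl alkoxymalonate with chain A on C1, free tertiary C4 hydroxyl and 2-(phenylsulfonyl)ethyl arm | CC(C)(C)[Si](C)(C)OC/C(C)=C\CCC(C(=O)OC)(C(=O)OC)O[C@@H](CC/C(C)=C\CO[Si](C)(C)C(C)(C)C)[C@](C)(O)CCS(=O)(=O)c1ccccc1
A6 | alternative 3 | bridged keto lactone with the sulfone on C6 and both protected side chains | CC(C)(C)[Si](C)(C)OC/C(C)=C\CC[C@@]12O[C@@H](CC/C(C)=C\CO[Si](C)(C)C(C)(C)C)[C@@](C)(C[C@H](S(=O)(=O)c3ccccc3)C1=O)OC2=O
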